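Its constants stand for no real mixture; no experiment stands behind them.

The target, once made, leaves by two roads, and how that exit divides is what I reckon here.

    substrate + partner → target, rate k1*[substrate]*[partner]^0.5 (k1 = 0.019 /M^0.5/s)
    substrate + target → side product (k2 = 0.51 /M/s)
    substrate ⇌ dormant form (K3 = 3.0, k3 = 0.012 /s)
    target ⇌ isomer of the product (K4 = 5.4, k4 = 0.0044 /s)

| setting | delta | zeta | beta | gamma |
|---|---|---|---|---|
| substrate | 0.020 M | 0.020 M | 0.020 M | 0.020 M (fed, over 15 min) |
| partner | 0.900 equiv (fed, over 15 min) | 0.900 equiv (in portions, 5, over 15 min) | 0.900 equiv | 0.900 equiv |
| time | 20 min | 20 min | 20 min | 20 min |
| remark | all else is in the flask from the start; the feed brings no volume worth counting | first portion at the start, last at 15 min | everything together at the start | all else is in the flask from the start; the feed brings no volume worth counting |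

- percentages count the substrate that a species holds: one side product counts as two
- run time (delta): 20 min

1. the flask with the highest amount of side product, in percent of the substrate charged ("all alike" if they lie within 1.5 percentage points) (delta / zeta / beta / gamma / all alike)
2. final side product, as a percentage of the substrate charged, in delta
3. final side product, as a percentage of the substrate charged, in zeta
4. final side product, as a percentage of the substrate charged, in beta
5. final side product, as a percentage of the substrate charged, in gamma

I take gamma, where the substrate is fed. Partner stands in neither loss of target, but it consumes substrate, so it can still shift how the target divides. One road is the drift to the isomer of the product, with a forward time of 3.79 min. The other is the side step, pseudo-first-order in target, whose one other concentration is free substrate. In gamma the dormant equilibrium relaxes with a half-life of 0.722 min, shorter than the 2.22 min of the drift, so I take free substrate as 0.250 of the unconverted pool. With the whole charge as that pool, a target meets the side step in 6.54 min. The drift time over the side time is my branch number, 0.580: side-step events per target drifting to isomer. It is rough, since the pool shrinks and the isomer can return. Each event costs two substrates, so I expect side product at 1.16 times the isomer, both as fractions of the charge. This gives the split, not the amount, and my reckoning stops there.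

The forecast reads 22% in delta, 25% in zeta, 26% in beta and 11% in gamma, on the ground that “feeding the substrate slowly starves that step”.

The flasks give 20.3% in delta, 22.1% in zeta, 28.0% in beta and 18.3% in gamma. Gamma holds 19.1% isomer at 20.0 min, so my ratio gives 22.2% side product against that 18.3%. The neighbour of gamma, charged at 0.0050 M with the same equivalents, has a branch number of 0.145. It holds 14.4% isomer, so the ratio gives 4.18% side product, and that flask ends with 4.30%.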